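**Plan**
- Retrosynthesis: both aryl–CH2 bonds are cut first, so that each benzylic carbon becomes the α-carbon of an acetic acid side chain. The two carboxyl carbons are then rejoined as the C=C of a cyclohexene, one ring C–O bond is opened to a 1,4-diol, and the bonds from C3 and C4 to the two side-chain carbons are cut by a retro-[4+2].
- Enabling feature: C3 and C4 of the oxolane are trans-vicinal CH groups, each bonded to one OCH2 and one ArCH2. They correspond to C1 and C2 of a trans-cyclohex-4-ene-1,2-dicarboxylate, whose ring carbons C3 and C6 are the future benzylic carbons and whose ester carbons are the future OCH2 groups.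
- Forward order: fumarate diester, Diels–Alder reaction (temporary carbocycle), reduction, oxolane ring by intramolecular etherification, ozonolytic opening of the carbocycle, redox-active esters, two nickel-catalysed decarboxylative arylations.
- Stereochemistry: the trans relation comes from the E-fumarate and the absolute (3R,4R) configuration from the two (1S,2R,5S)-menthyl groups in the cycloaddition. Neither centre is touched afterwards, and the descriptors stay R,R throughout.

Key step: step 2

Assumption: the (1S,2R,5S)-menthyl ester, aluminium-bound in the s-trans enoate conformation, is taken to expose the fumarate face that leads to the (1R,2R) adduct; if the opposite sense were found, the antipodal menthol would be used in step 1.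

Stoichiometry: in steps 1, 6 and 7 two molecules of one partner are built into each molecule of product; the first is given under Reactants and the second under Reagents that add atoms.

Step 1
Reactants: 1 fumaric acid; 2 (1S,2R,5S)-menthol
Product: 3 bis[(1S,2R,5S)-menthyl] fumarate
Conditions: 2 (2.2 equiv in all), TsOH·H2O (cat.), toluene, reflux, Dean–Stark trap
Reagents that add atoms: (1S,2R,5S)-menthol (second equivalent of 2), C[C@H]1CC[C@@H]([C@H](C1)O)C(C)C
Why: Fischer esterification of both carboxyl groups, each with one molecule of menthol, is driven to the diester by azeotropic removal of water; it proceeds by acyl–oxygen cleavage, so the carbinol centres of the auxiliary and the E geometry of the alkene are carried over unchanged.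

Step 2
Reactants: 3 bis[(1S,2R,5S)-menthyl] fumarate; 4 buta-1,3-diene
Product: 5 bis[(1S,2R,5S)-menthyl] (1R,2R)-cyclohex-4-ene-1,2-dicarboxylate
Conditions: i-Bu2AlCl (2 equiv, promoter), excess butadiene, toluene–hexane, −40 °C; aq. HCl work-up; recrystallisation
Reagents that add atoms: none
Why: Each ester carbonyl binds one i-Bu2AlCl, which lowers the LUMO of the fumarate and holds both enoate units s-trans, and the diene then adds in a concerted, suprafacial, normal-demand [4+2] cycloaddition (Diels–Alder reaction). The closest known reaction type is the aluminium-promoted asymmetric Diels–Alder reaction of dimenthyl fumarates with simple acyclic dienes. The cyclohexene ring is closed by intermolecular cycloaddition, both new σ bonds (C1–C6 and C2–C3 of the adduct) forming in the same transition state. The trans relation of C1 and C2 follows stereospecifically from the E alkene, and their absolute configuration from the two menthyl groups, whose isopropyl substituents cover the same face of the C2-symmetric dienophile and direct butadiene to the open face. Only facial selectivity is needed, because the diene is symmetric and endo and exo approaches to a C2-symmetric dienophile are identical; the double auxiliary at low temperature should secure it. Recrystallisation of 5 is expected to remove any minor (1S,2S) diastereomer.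

Step 3
Reactants: 5 bis[(1S,2R,5S)-menthyl] (1R,2R)-cyclohex-4-ene-1,2-dicarboxylate
Product: 6 [(1R,2R)-cyclohex-4-ene-1,2-diyl]dimethanol
Conditions: LiAlH4, THF, 0 °C to reflux; aqueous NaOH work-up; menthol recovered
Reagents that add atoms: none
Why: LiAlH4 ester reduction converts both esters into primary alcohols and leaves the isolated alkene alone, and the α-stereocentres are not at risk because hydride addition outpaces enolisation and the trans arrangement is in any case the more stable one.

Step 4
Reactants: 6 [(1R,2R)-cyclohex-4-ene-1,2-diyl]dimethanol
Product: 8 (3aR,7aR)-1,3,3a,4,7,7a-hexahydro-2-benzofuran, via monotosylate 7 (not isolated)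
Conditions: NaH (2.2 equiv), THF, 0 °C; TsCl (1.0 equiv), 0 °C to 50 °C; careful concentration (volatile product)
Reagents that add atoms: none
Why: One alkoxide is sulfonylated and the neighbouring alkoxide displaces the primary tosylate in a 5-exo-tet intramolecular Williamson etherification; substitution takes place at CH2 only, so both ring-fusion centres keep their configuration and the trans fusion follows from the trans-diol.

Step 5
Reactants: 8 (3aR,7aR)-1,3,3a,4,7,7a-hexahydro-2-benzofuran
Product: 11 2,2'-[(3R,4R)-oxolane-3,4-diyl]diacetic acid, via methoxy hydroperoxide aldehyde 9 (not isolated), via dialdehyde 10 (not isolated)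
Conditions: O3, CH2Cl2–MeOH, −78 °C; Me2S, −78 °C to rt; concentrate; then NaClO2, NaH2PO4, 2-methyl-2-butene, t-BuOH–H2O, rt
Reagents that add atoms: ozone, [O-][O+]=O; sodium chlorite, [Na+].[O-]Cl=O
Why: Ozonolysis of the only alkene (ether C–H bonds are inert to ozone at −78 °C), reductive work-up to the dialdehyde and Pinnick chlorite oxidation give the diacid, and the stereocentres cannot epimerise because they are β, not α, to the new carbonyl groups.

Step 6
Reactants: 11 2,2'-[(3R,4R)-oxolane-3,4-diyl]diacetic acid; 12 N-hydroxyphthalimide
Product: 13 bis(1,3-dioxoisoindolin-2-yl) 2,2'-[(3R,4R)-oxolane-3,4-diyl]diacetate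
Conditions: 12 (2.2 equiv in all), N,N'-diisopropylcarbodiimide (2.2 equiv), DMAP (cat.), CH2Cl2, rt
Reagents that add atoms: N-hydroxyphthalimide (second equivalent of 12), ON1C(=O)c2ccccc2C1=O
Why: Carbodiimide esterification with DMAP catalysis (Steglich-type) turns both primary carboxylic acids into N-acyloxyphthalimide redox-active esters under neutral conditions that affect neither the ether nor the stereocentres.

Step 7
Reactants: 13 bis(1,3-dioxoisoindolin-2-yl) 2,2'-[(3R,4R)-oxolane-3,4-diyl]diacetate; 14 4-iodo-1,2-dimethoxybenzene
Product: 15 (3R,4R)-3,4-bis[(3,4-dimethoxyphenyl)methyl]oxolane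
Conditions: 14 (3 equiv in all), NiBr2(MeOCH2CH2OMe) (20 mol %), 4,4'-di-tert-butyl-2,2'-bipyridine (20 mol %), Zn powder (4 equiv), N,N-dimethylacetamide, rt
Reagents that add atoms: 4-iodo-1,2-dimethoxybenzene (second equivalent of 14), COc1ccc(I)cc1OC
Why: Nickel-catalysed decarboxylative cross-electrophile coupling of primary N-acyloxyphthalimides with aryl iodides: zinc reduces the divalent nickel precatalyst to zerovalent nickel, which adds the aryl iodide; single-electron reduction of each ester releases phthalimide anion, CO2 and a primary alkyl radical that is captured at nickel, and reductive elimination forms each CH2–aryl bond while the ring stereocentres, one carbon away from the radical, stay untouched.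

**Compound list**
1 | fumaric acid | OC(=O)/C=C/C(=O)O | starting material
2 | (1S,2R,5S)-menthol | C[C@H]1CC[C@@H]([C@H](C1)O)C(C)C | starting material
3 | bis[(1S,2R,5S)-menthyl] fumarate | C[C@H]1CC[C@@H]([C@H](C1)OC(=O)/C=C/C(=O)O[C@H]2C[C@@H](C)CC[C@@H]2C(C)C)C(C)C | intermediate
4 | buta-1,3-diene | C=CC=C | starting material
5 | bis[(1S,2R,5S)-menthyl] (1R,2R)-cyclohex-4-ene-1,2-dicarboxylate | C[C@H]1CC[C@@H]([C@H](C1)OC(=O)[C@@H]2CC=CC[C@H]2C(=O)O[C@H]3C[C@@H](C)CC[C@@H]3C(C)C)C(C)C | intermediate
6 | [(1R,2R)-cyclohex-4-ene-1,2-diyl]dimethanol | OC[C@@H]1CC=CC[C@H]1CO | intermediate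
7 | [(1R,6R)-6-(hydroxymethyl)cyclohex-3-en-1-yl]methyl 4-methylbenzenesulfonate (present as its sodium alkoxide) | Cc1ccc(cc1)S(=O)(=O)OC[C@@H]1CC=CC[C@H]1CO | intermediate
8 | (3aR,7aR)-1,3,3a,4,7,7a-hexahydro-2-benzofuran (trans-fused) | C1=CC[C@H]2COC[C@@H]2C1 | intermediate
9 | 2-[(3R,4R)-4-(2-hydroperoxy-2-methoxyethyl)oxolan-3-yl]acetaldehyde (both epimers at the peroxyacetal carbon) | COC(OO)C[C@H]1COC[C@@H]1CC=O | intermediate
10 | 2,2'-[(3R,4R)-oxolane-3,4-diyl]diacetaldehyde | O=CC[C@H]1COC[C@@H]1CC=O | intermediate
11 | 2,2'-[(3R,4R)-oxolane-3,4-diyl]diacetic acid | OC(=O)C[C@H]1COC[C@@H]1CC(=O)O | intermediate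
12 | N-hydroxyphthalimide | ON1C(=O)c2ccccc2C1=O | starting material
13 | bis(1,3-dioxoisoindolin-2-yl) 2,2'-[(3R,4R)-oxolane-3,4-diyl]diacetate | O=C(C[C@H]1COC[C@@H]1CC(=O)ON1C(=O)c2ccccc2C1=O)ON1C(=O)c2ccccc2C1=O | intermediate
14 | 4-iodo-1,2-dimethoxybenzene | COc1ccc(I)cc1OC | starting material
15 | (3R,4R)-3,4-bis[(3,4-dimethoxyphenyl)methyl]oxolane (trans-3,4-bis(3,4-dimethoxybenzyl)tetrahydrofuran) | COc1ccc(C[C@H]2COC[C@@H]2Cc2ccc(OC)c(OC)c2)cc1OC | target

**Step count**
Total steps: 7. Longest linear sequence: 7 steps (1 → 3 → 5 → 6 → 8 → 11 → 13 → 15).

**Steps most likely to fail**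

Step 7. Two couplings must succeed in one molecule. The second alkyl radical may be reduced to a methyl group, or may add to the electron-rich ring installed by the first coupling before nickel captures it, and the aryl iodide may be used up by homocoupling. The fallback sets out from diacid 11 and replaces radical capture at nickel by polar substitution. Photochemical iododecarboxylation of both acid groups (PhI(OAc)2, I2, 1,2-dichloroethane, hν) should give (3R,4R)-3,4-bis(iodomethyl)oxolane F1. Commercial 4-bromo-1,2-dimethoxybenzene and Mg in THF give (3,4-dimethoxyphenyl)magnesium bromide F2. Copper-catalysed Grignard alkylation of F1 with excess F2 (Li2CuCl4 cat., THF, −10 °C to rt) returns to the route at target 15.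

Step 5. The 1,6-dialdehyde may undergo intramolecular aldol condensation before it is oxidised, and the very polar diacid may be lost to the salt-laden aqueous phase on extraction. The fallback sets out from ether 8 and avoids any free aldehyde. Ozonolysis in methanolic NaOH–CH2Cl2 at −78 °C should convert the alkene directly into dimethyl 2,2'-[(3R,4R)-oxolane-3,4-diyl]diacetate F3, which is easily extracted and purified. Saponification (LiOH, THF–H2O, then acidification and evaporation) returns to the route at diacid 11.

Step 2. Facial discrimination may be incomplete, or the Lewis acid may oligomerise the diene, leaving an adduct that crystallisation cannot bring to diastereomeric purity. The fallback sets out from buta-1,3-diene 4 and takes the absolute configuration from a resolution instead of an auxiliary. Uncatalysed thermal cycloaddition with commercial diethyl fumarate (sealed vessel, about 110 °C, hydroquinone) should give rac-diethyl trans-cyclohex-4-ene-1,2-dicarboxylate F4. Saponification (KOH, EtOH–H2O) gives rac-trans-cyclohex-4-ene-1,2-dicarboxylic acid F5. Fractional crystallisation of its salt with a single enantiomer of 1-phenylethylamine, using whichever antipode of the base crystallises with the wanted acid, gives (1R,2R)-cyclohex-4-ene-1,2-dicarboxylic acid F6. LiAlH4 reduction in THF returns to the route at diol 6.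

**Further compounds**
F1 | step 7 | (3R,4R)-3,4-bis(iodomethyl)oxolane | IC[C@H]1COC[C@@H]1CI
F2 | step 7 | (3,4-dimethoxyphenyl)magnesium bromide | COc1ccc([Mg]Br)cc1OC
F3 | step 5 | dimethyl 2,2'-[(3R,4R)-oxolane-3,4-diyl]diacetate | COC(=O)C[C@H]1COC[C@@H]1CC(=O)OC
F4 | step 2 | rac-diethyl trans-cyclohex-4-ene-1,2-dicarboxylate (one enantiomer drawn) | CCOC(=O)[C@@H]1CC=CC[C@H]1C(=O)OCC
F5 | step 2 | rac-trans-cyclohex-4-ene-1,2-dicarboxylic acid (one enantiomer drawn) | OC(=O)[C@@H]1CC=CC[C@H]1C(=O)O
F6 | step 2 | (1R,2R)-cyclohex-4-ene-1,2-dicarboxylic acid | OC(=O)[C@@H]1CC=CC[C@H]1C(=O)O
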